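All runs were computed with constants of no real substance; scatter was added.

3 questions stand over winter and midnight, and they turn on the end state: the average length is the monomer in chains divided by the chains begun.

| setting | violet | grey | winter | midnight |
|---|---|---|---|---|
| free monomer | 0.40 M (fed, over 12 h) | 0.40 M (fed, over 12 h) | 0.40 M (fed, over 12 h) | 0.40 M (fed, over 40 h) |
| initiator | 1 mol% | 4 mol% | 2 mol% | 2 mol% |
| remark | run made earlier | run made earlier |  |  |
| time |  |  | 4.0 d | 4.0 d |

| run | time / d | monomer in chains / % |
|---|---|---|
| violet | 0.208 | 1.0 |
| violet | 0.625 | 13.1 |
| violet | 1.04 | 26.3 |
| violet | 1.67 | 44.0 |
| violet | 2.50 | 61.3 |
| grey | 0.208 | 3.8 |
| grey | 0.333 | 12.5 |
| grey | 0.625 | 43.5 |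
| grey | 1.25 | 79.4 |
| grey | 2.50 | 97.7 |

(scatter of a reading: 1 percentage point)

* which of the two ends with the longer chains by the average number of monomer units in a chain (chains begun, living or dead) ("neither" if they lie within 10%) (winter / midnight / neither)
* average number of monomer units in a chain (chains begun, living or dead) at the end, winter
* average number of monomer units in a chain (chains begun, living or dead) at the end, midnight

- the average divides the monomer in chains by the number of chains begun, living and dead together
- candidate steps: free monomer + initiator -> living end + monomer in chains; free monomer + living end -> monomer in chains + living end; initiator -> spent initiator
- the earlier runs do not show the number of chains; that part of a forecast is a guess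
- percentages count the whole charge, also what has not yet gone in

The reckoning here starts from the tail of the violet run. Between 1.67 d and 2.50 d the logarithm of the free monomer left falls at 0.445 /d, a pseudo-first-order slope read with the scatter of the readings. The tail of the grey run gives 1.75 /d, which is 3.93 times as steep for 4.00 times the loading, so the slope follows the loading. At 2 mol% it should be 0.890 /d.

Free monomer enters on average at the middle of its dosing time, so at 4.0 d winter should keep 3.55%. In midnight it enters on average 0.583 d later, so midnight should keep somewhat more. The loading then gives 50.0 units. This ratio of monomer charged to initiator charged is named the full-start length: the average length at complete conversion if each initiator starts one chain. Multiplied by winter's conversion, it gives 48.2 for winter. Midnight has the same loading and so the same full-start length, and its somewhat lower conversion puts it a little under that figure, so this reckoning says neither. Its weak link is the start itself: the slope reads the growth constant times the number of living ends, and the earlier runs do not show the number of chains.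

The forecast put 51 for winter and 60 for midnight, with midnight longer, on the judgement that under the slower feed “any decay wastes more initiator”. It differs here from the reckoning above.

The flasks give 265 for winter and 441 for midnight, so midnight ends longer, and the difference in dosing time is the main reason for that gap.

    free monomer + initiator → living end + monomer in chains (k = 1.30 /M/h)
    free monomer + living end → monomer in chains + living end, rate k2*[living end]*[free monomer] (k = 24.0 /M/h)
    initiator → spent initiator (k = 0.370 /h)

Winter's 95.4% of monomer in chains on the full-start length makes 47.7, against 265, so its start share, the initiator efficiency, was 18.0%. Winter's chains are longer than the full-start length because the path from initiator to spent initiator acts together with the slow addition of free monomer: at 0.500 d initiator stands at 0.0718% of its charge, and winter without that path gives 51.4. The neighbour flask, winter with 0.10 M of free monomer at the same loading, keeps the full-start length, and its 24.3% and 187 give a start share of 6.49%.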